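**Plan**

- Retrosynthetic cuts: the acetyl–O bond at C10; the two C–O bonds of the oxirane (O–C8 and O–C9), leading back to a 2-arylallyl alcohol; the angeloyl–O(phenol) bond; the aryl–alkenyl bond C4–C8; the acyl–O bond at C7.
- Enabling feature: the oxirane C8–O–C9 carries at C8 only the benzene ring and the oxygenated C10 arm, so C8=C9 with a free C10 hydroxyl is a 1,1-disubstituted allylic alcohol, fit for hydroxyl-directed oxygen transfer.
- Forward: methyl 4-bromo-3-hydroxybenzoate is silylated, reduced, esterified at C7 and borylated; Suzuki coupling with silylated 2-bromoallyl alcohol joins C4–C8; the phenol silyl group is exchanged for the angeloyl group; the C10 hydroxyl is freed.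
- The oxirane is the only ring made. It is closed on the fully acylated allylic alcohol, and acetylation of C10 comes last.
- Stereochemistry: C2 of the butanoate comes from (R)-2-methylbutanoic acid, the Z alkene from angelic acid, and C8 from L-(+)-diisopropyl tartrate in the epoxidation.

Key step: step 10

Remark on labels: thymol numbering is used. C1 is the ring carbon bearing C7 (the CH2O group), C3 bears the phenol oxygen, C4 bears C8; C8 is the quaternary oxirane carbon, C9 the oxirane CH2, C10 the CH2O arm.

Remark on descriptors: the C8 descriptor is S in the epoxy alcohol and R in the final acetate. No bond at C8 changes; the acetoxymethyl arm simply outranks the oxirane CH2 in the CIP order, whereas the hydroxymethyl arm does not.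

Assumption: the silyl ether of 2-bromoallyl alcohol is made in one step rather than bought.

**Route**

Step 1
Reactants: 1 methyl 4-bromo-3-hydroxybenzoate
Product: 2 methyl 4-bromo-3-(tert-butyldimethylsilyloxy)benzoate
Conditions: TBSCl, imidazole, DMF, rt
Reagents that add atoms: tert-butyldimethylsilyl chloride, CC(C)(C)[Si](C)(C)Cl
Why: Imidazole-promoted O-silylation of a phenol (silyl ether protection) is routine beside an ortho bromine and removes the acidic proton before the hydride reduction and the esterification at C7.

Step 2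
Reactants: 2 methyl 4-bromo-3-(tert-butyldimethylsilyloxy)benzoate
Product: 3 [4-bromo-3-(tert-butyldimethylsilyloxy)phenyl]methanol
Conditions: iBu2AlH (DIBAL-H), CH2Cl2, −78 to 0 °C; aqueous potassium sodium tartrate work-up
Reagents that add atoms: none
Why: Hydride reduction of a benzoate ester to the benzylic alcohol with iBu2AlH at low temperature should leave the aryl bromide and the aryl silyl ether untouched.

Step 3
Reactants: 3 [4-bromo-3-(tert-butyldimethylsilyloxy)phenyl]methanol; 4 (R)-2-methylbutanoic acid
Product: 5 4-bromo-3-(tert-butyldimethylsilyloxy)benzyl (2R)-2-methylbutanoate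
Conditions: EDC·HCl, DMAP (cat.), CH2Cl2, 0 °C to rt
Reagents that add atoms: none
Why: Steglich-type carbodiimide esterification of a primary benzylic alcohol is mild enough that the alpha stereocentre of 4, which has no alpha heteroatom to acidify it, should be carried over unchanged as the (R) centre of the C7 ester.

Step 4
Reactants: 5 4-bromo-3-(tert-butyldimethylsilyloxy)benzyl (2R)-2-methylbutanoate
Product: 6 3-(tert-butyldimethylsilyloxy)-4-(4,4,5,5-tetramethyl-1,3,2-dioxaborolan-2-yl)benzyl (2R)-2-methylbutanoate
Conditions: B2pin2, Pd(dppf)Cl2 (cat.), KOAc, 1,4-dioxane, 85 °C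
Reagents that add atoms: bis(pinacolato)diboron, CC1(C)OB(OC1(C)C)B1OC(C)(C)C(C)(C)O1
Why: Miyaura borylation of an aryl bromide under Pd(dppf)Cl2 with the weak base KOAc tolerates the alkyl ester and the aryl silyl ether and turns C4 into the nucleophilic partner for the coupling.

Step 5
Reactants: 7 2-bromoallyl alcohol (2-bromoprop-2-en-1-ol)
Product: 8 (2-bromoprop-2-en-1-yloxy)(tert-butyl)dimethylsilane
Conditions: TBSCl, imidazole, CH2Cl2, 0 °C to rt
Reagents that add atoms: tert-butyldimethylsilyl chloride, CC(C)(C)[Si](C)(C)Cl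
Why: Standard silyl ether protection of a primary allylic alcohol keeps the C10 oxygen masked, so that later the phenol is the only free hydroxyl when the angeloyl group is put on.

Step 6
Reactants: 6 3-(tert-butyldimethylsilyloxy)-4-(4,4,5,5-tetramethyl-1,3,2-dioxaborolan-2-yl)benzyl (2R)-2-methylbutanoate; 8 (2-bromoprop-2-en-1-yloxy)(tert-butyl)dimethylsilane
Product: 9 3-(tert-butyldimethylsilyloxy)-4-[3-(tert-butyldimethylsilyloxy)prop-1-en-2-yl]benzyl (2R)-2-methylbutanoate
Conditions: Pd(dppf)Cl2 (cat.), K3PO4, 1,4-dioxane/H2O, 60 °C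
Reagents that add atoms: none
Why: Suzuki–Miyaura coupling of an aryl pinacol boronate with a 2-bromoalkene forms the C4–C8 bond with the C8=C9 alkene already in place, the allylic silyl ether being no leaving group for a palladium allyl pathway.

Step 7
Reactants: 9 3-(tert-butyldimethylsilyloxy)-4-[3-(tert-butyldimethylsilyloxy)prop-1-en-2-yl]benzyl (2R)-2-methylbutanoate
Product: 10 4-[3-(tert-butyldimethylsilyloxy)prop-1-en-2-yl]-3-hydroxybenzyl (2R)-2-methylbutanoate
Conditions: KHF2, MeOH, rt
Reagents that add atoms: none
Why: Chemoselective fluoride desilylation: KHF2 in methanol at room temperature cleaves aryl silyl ethers (phenoxide leaving group) much faster than primary alkyl silyl ethers and is too mild to touch the C7 ester.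

Step 8
Reactants: 10 4-[3-(tert-butyldimethylsilyloxy)prop-1-en-2-yl]-3-hydroxybenzyl (2R)-2-methylbutanoate; 11 angelic acid ((Z)-2-methylbut-2-enoic acid)
Product: 13 2-[3-(tert-butyldimethylsilyloxy)prop-1-en-2-yl]-5-{[(2R)-2-methylbutanoyloxy]methyl}phenyl (Z)-2-methylbut-2-enoate, via angelic 2,4,6-trichlorobenzoic anhydride 12 (not isolated)
Conditions: 11, 2,4,6-trichlorobenzoyl chloride, Et3N, toluene, rt; then 10, toluene, rt to 40 °C (no DMAP)
Reagents that add atoms: 2,4,6-trichlorobenzoyl chloride, O=C(Cl)c1c(Cl)cc(Cl)cc1Cl (its atoms stay in 12 only and none of them reaches 13)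
Why: Yamaguchi-type mixed-anhydride esterification in which the phenol attacks the unhindered angeloyl carbonyl of 12 and not the shielded 2,4,6-trichlorobenzoyl carbonyl, run without DMAP and without strong heating so that the Z alkene should not isomerise to the tiglate.

Step 9
Reactants: 13 2-[3-(tert-butyldimethylsilyloxy)prop-1-en-2-yl]-5-{[(2R)-2-methylbutanoyloxy]methyl}phenyl (Z)-2-methylbut-2-enoate
Product: 14 2-(3-hydroxyprop-1-en-2-yl)-5-{[(2R)-2-methylbutanoyloxy]methyl}phenyl (Z)-2-methylbut-2-enoate
Conditions: HF·pyridine, pyridine, THF, 0 °C to rt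
Reagents that add atoms: none
Why: Acidic fluoride desilylation of a primary silyl ether with pyridine-buffered HF·pyridine frees the C10 hydroxyl without forming an alkoxide, so the angeloyl group should stay on the phenol oxygen and not move to C10.

Step 10
Reactants: 14 2-(3-hydroxyprop-1-en-2-yl)-5-{[(2R)-2-methylbutanoyloxy]methyl}phenyl (Z)-2-methylbut-2-enoate
Product: 15 2-[(2S)-2-(hydroxymethyl)oxiran-2-yl]-5-{[(2R)-2-methylbutanoyloxy]methyl}phenyl (Z)-2-methylbut-2-enoate
Conditions: Ti(OiPr)4 (cat.), L-(+)-diisopropyl tartrate (cat.), tBuOOH (anhydrous, in isooctane), 4 Å molecular sieves, CH2Cl2, −20 °C; non-basic work-up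
Reagents that add atoms: tert-butyl hydroperoxide, CC(C)(C)OO
Why: Katsuki–Sharpless asymmetric epoxidation: the C10 hydroxyl of 14 and tBuOOH exchange for isopropoxide on one titanium of the dimeric tartrate complex [Ti(DIPT)(OiPr)2]2, and the bound peroxide passes its distal oxygen to C8=C9 inside this complex, so that O–C8 and O–C9 form in one concerted step. The closest known reactions are the titanium–tartrate epoxidations of 2-methylallyl alcohol and of 2-arylprop-2-en-1-ols. The oxirane, the only ring made, closes by this concerted [2+1] oxygen-atom transfer to the alkene and not by a stepwise displacement. The stereocentre C8 is set by the L-(+)-tartrate ligand acting through the titanium-bound C10 alkoxide: it selects the alkene face that gives (S)-glycidol from allyl alcohol and (S)-2-methylglycidol from 2-methylallyl alcohol, and because the aryl group takes the place of H or CH3 as the lowest-ranked substituent at C8 the product should be the (S)-epoxy alcohol. The step needs chemoselectivity for C8=C9 over the angeloyl alkene, which follows because that alkene is electron-poor and has no hydroxyl to bind titanium. It also needs the aryl ester and the new epoxide to survive, which catalytic titanium, molecular sieves, −20 °C and a non-basic work-up should secure, while the acylated phenol rules out attack of a phenoxide on C9.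

Step 11
Reactants: 15 2-[(2S)-2-(hydroxymethyl)oxiran-2-yl]-5-{[(2R)-2-methylbutanoyloxy]methyl}phenyl (Z)-2-methylbut-2-enoate
Product: 16 2-[(2R)-2-(acetoxymethyl)oxiran-2-yl]-5-{[(2R)-2-methylbutanoyloxy]methyl}phenyl (Z)-2-methylbut-2-enoate
Conditions: Ac2O, pyridine, CH2Cl2, 0 °C to rt
Reagents that add atoms: acetic anhydride, CC(=O)OC(C)=O
Why: Pyridine-mediated acetylation of a primary alcohol with acetic anhydride in the cold touches no bond at C8 and should leave the epoxide, both esters and the Z alkene alone.

**Compound list**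

1 | methyl 4-bromo-3-hydroxybenzoate | COC(=O)c1ccc(Br)c(O)c1 | starting material
2 | methyl 4-bromo-3-(tert-butyldimethylsilyloxy)benzoate | COC(=O)c1ccc(Br)c(O[Si](C)(C)C(C)(C)C)c1 | intermediate
3 | [4-bromo-3-(tert-butyldimethylsilyloxy)phenyl]methanol | OCc1ccc(Br)c(O[Si](C)(C)C(C)(C)C)c1 | intermediate
4 | (R)-2-methylbutanoic acid | CC[C@@H](C)C(=O)O | starting material
5 | 4-bromo-3-(tert-butyldimethylsilyloxy)benzyl (2R)-2-methylbutanoate | CC(C)(C)[Si](C)(C)Oc1cc(COC(=O)[C@H](C)CC)ccc1Br | intermediate
6 | 3-(tert-butyldimethylsilyloxy)-4-(4,4,5,5-tetramethyl-1,3,2-dioxaborolan-2-yl)benzyl (2R)-2-methylbutanoate | CC(C)(C)[Si](C)(C)Oc1cc(COC(=O)[C@H](C)CC)ccc1B1OC(C)(C)C(C)(C)O1 | intermediate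
7 | 2-bromoallyl alcohol (2-bromoprop-2-en-1-ol) | OCC(Br)=C | starting material
8 | (2-bromoprop-2-en-1-yloxy)(tert-butyl)dimethylsilane | C=C(Br)CO[Si](C)(C)C(C)(C)C | intermediate
9 | 3-(tert-butyldimethylsilyloxy)-4-[3-(tert-butyldimethylsilyloxy)prop-1-en-2-yl]benzyl (2R)-2-methylbutanoate | CC(C)(C)[Si](C)(C)Oc1cc(COC(=O)[C@H](C)CC)ccc1C(=C)CO[Si](C)(C)C(C)(C)C | intermediate
10 | 4-[3-(tert-butyldimethylsilyloxy)prop-1-en-2-yl]-3-hydroxybenzyl (2R)-2-methylbutanoate | Oc1cc(COC(=O)[C@H](C)CC)ccc1C(=C)CO[Si](C)(C)C(C)(C)C | intermediate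
11 | angelic acid ((Z)-2-methylbut-2-enoic acid) | C/C=C(/C)C(=O)O | starting material
12 | angelic 2,4,6-trichlorobenzoic anhydride | C/C=C(/C)C(=O)OC(=O)c1c(Cl)cc(Cl)cc1Cl | intermediate (not isolated)
13 | 2-[3-(tert-butyldimethylsilyloxy)prop-1-en-2-yl]-5-{[(2R)-2-methylbutanoyloxy]methyl}phenyl (Z)-2-methylbut-2-enoate | C/C=C(/C)C(=O)Oc1cc(COC(=O)[C@H](C)CC)ccc1C(=C)CO[Si](C)(C)C(C)(C)C | intermediate
14 | 2-(3-hydroxyprop-1-en-2-yl)-5-{[(2R)-2-methylbutanoyloxy]methyl}phenyl (Z)-2-methylbut-2-enoate | C/C=C(/C)C(=O)Oc1cc(COC(=O)[C@H](C)CC)ccc1C(=C)CO | intermediate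
15 | 2-[(2S)-2-(hydroxymethyl)oxiran-2-yl]-5-{[(2R)-2-methylbutanoyloxy]methyl}phenyl (Z)-2-methylbut-2-enoate | C/C=C(/C)C(=O)Oc1cc(COC(=O)[C@H](C)CC)ccc1[C@]1(CO)CO1 | intermediate
16 | 2-[(2R)-2-(acetoxymethyl)oxiran-2-yl]-5-{[(2R)-2-methylbutanoyloxy]methyl}phenyl (Z)-2-methylbut-2-enoate | C/C=C(/C)C(=O)Oc1cc(COC(=O)[C@H](C)CC)ccc1[C@]1(COC(C)=O)CO1 | target

**Totals**

Total step count: 11.
Longest linear sequence: 10 steps (from 1 to 16 through steps 1 to 4 and 6 to 11); step 5 is a one-step side branch.

**Steps most likely to fail**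

Step 10. What may go wrong:
- slow oxygen transfer to the hindered, ortho-acyloxy-substituted alkene with loss of enantioface selectivity;
- shift of the angeloyl group from the phenol oxygen to the titanium-bound C10 oxygen;
- opening of the 2-aryl epoxide by isopropoxide.

Fallback: the epoxide is made without titanium and the C8 configuration is then sorted by an enzyme. Setting out from 14, mCPBA with NaHCO3 in CH2Cl2 at 0 °C should give the epoxy alcohol as the mixture of both C8 epimers F1. This is a Prilezhaev epoxidation of the electron-rich 1,1-disubstituted alkene that leaves the electron-poor angeloyl alkene alone. A lipase chosen by a screen (immobilised Burkholderia cepacia lipase or Candida antarctica lipase B), with vinyl acetate in tert-butyl methyl ether, then acetylates the primary hydroxyl of one epimer preferentially. Which epimer reacts faster has to be found by experiment. If the enzyme takes the unwanted epimer, that is removed as the C8 epimer of the target acetate F2 and the unreacted alcohol is 15, where the route is rejoined before step 11. If the enzyme prefers the wanted epimer, the acetate fraction is already 16.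

Step 8. What may go wrong:
- isomerisation of the Z alkene to the E (tigloyl) isomer under base or nucleophile;
- acyl transfer from the wrong carbonyl of the mixed anhydride.

Fallback: the Z geometry is built after the ester bond is made. Setting out from 10, esterification with but-2-ynoic acid (DCC, CH2Cl2, 0 °C) should give the aryl but-2-ynoate F3, which has no alkene geometry to lose. Syn hydrostannation with Bu3SnH under Pd(PPh3)4 catalysis places tin on the alpha carbon and should give the (E)-2-(tributylstannyl)but-2-enoate F4. Stille methylation (MeI, Pd2(dba)3, AsPh3, CuI, DMF) then replaces tin by CH3 with retention of geometry, and the route is rejoined at 13.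

Step 6. What may go wrong:
- protodeboronation of the ortho-silyloxy arylboronate;
- slow transmetalation at the hindered position;
- early loss of the aryl silyl ether or ester hydrolysis in aqueous base.

Fallback: the polarity of the coupling is reversed, so boron sits on the small partner. Setting out from 8, borylation of the alkenyl bromide (B2pin2, PdCl2(PPh3)2, PPh3, KOPh, toluene, 50 °C) should give the alkenyl pinacol boronate F5. This is coupled with aryl bromide 5 (Pd(dppf)Cl2, K3PO4, 1,4-dioxane/H2O, 60 °C) in a Suzuki–Miyaura reaction, and the route is rejoined at 9. Step 4 is then not needed.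

**Further compounds**

F1 | step 10 | 2-[2-(hydroxymethyl)oxiran-2-yl]-5-{[(2R)-2-methylbutanoyloxy]methyl}phenyl (Z)-2-methylbut-2-enoate, mixture of both C8 epimers | C/C=C(/C)C(=O)Oc1cc(COC(=O)[C@H](C)CC)ccc1C1(CO)CO1
F2 | step 10 | 2-[(2S)-2-(acetoxymethyl)oxiran-2-yl]-5-{[(2R)-2-methylbutanoyloxy]methyl}phenyl (Z)-2-methylbut-2-enoate, the C8 epimer of 16 | C/C=C(/C)C(=O)Oc1cc(COC(=O)[C@H](C)CC)ccc1[C@@]1(COC(C)=O)CO1
F3 | step 8 | 2-[3-(tert-butyldimethylsilyloxy)prop-1-en-2-yl]-5-{[(2R)-2-methylbutanoyloxy]methyl}phenyl but-2-ynoate | CC#CC(=O)Oc1cc(COC(=O)[C@H](C)CC)ccc1C(=C)CO[Si](C)(C)C(C)(C)C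
F4 | step 8 | 2-[3-(tert-butyldimethylsilyloxy)prop-1-en-2-yl]-5-{[(2R)-2-methylbutanoyloxy]methyl}phenyl (E)-2-(tributylstannyl)but-2-enoate | C/C=C(/[Sn](CCCC)(CCCC)CCCC)C(=O)Oc1cc(COC(=O)[C@H](C)CC)ccc1C(=C)CO[Si](C)(C)C(C)(C)C
F5 | step 6 | tert-butyldimethyl{[2-(4,4,5,5-tetramethyl-1,3,2-dioxaborolan-2-yl)prop-2-en-1-yl]oxy}silane | C=C(CO[Si](C)(C)C(C)(C)C)B1OC(C)(C)C(C)(C)O1
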